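**Retrosynthetic overview**
1. Fertidin (14) ⇒ jaeschkeanadiol (12) + p-anisoyl chloride (13). Only the secondary OH is acylated.
2. The C3 carbinol of 12 ⇒ i-Pr addition to the trans-hydroazulenone 11, on the face anti to the angular methyl.
3. C3a–H and C4–OH ⇒ one syn hydroboration of the C3a=C4 alkene of cycloheptadiene 6. The ester shields C6=C7 from borane and is later reduced to the C6 methyl.
4. Key step: the seven-membered ring, the C8a quaternary centre and both ring alkenes ⇒ Rh(II)-catalysed enantioselective cyclopropanation / divinylcyclopropane Cope (formal [4+3]) of vinylcyclopentene 3 with vinyldiazoacetate 5.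
5. Ring order: the five-membered ring is bought (bromoenone 1). The seven-membered ring is made in one step (step 4).

Assumption 1: azulene numbering is used. C3 = C(OH)(iPr), C3a = ring-fusion CH, C4 = CH–O, C6 = C(Me)=, C8a = C(Me). The target is (3R,3aS,4S,8aR).
Assumption 2: the sense of induction of Rh2(S-DOSP)4 is assigned from the known outcome of styrene cyclopropanation (S catalyst gives the 1S,2S product with vinyldiazoacetates) and a boat Cope transition state. If it proves reversed, the equally available R catalyst is used.

**Step 1**
Reactants: 1, 2-bromo-3-methylcyclopent-2-en-1-one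
Product: 2, 6-bromo-7-methyl-1,4-dioxaspiro[4.4]non-6-ene
Conditions: ethylene glycol, p-TsOH (cat.), benzene, Dean–Stark reflux
Reagents that add atoms: ethylene glycol, OCCO
Why: Acid-catalysed ketalisation; the α-bromine stops β,γ-migration of the C=C, and the dioxolane masks the future C3 ketone through the carbenoid, borane and hydride steps (no stereocentre).

**Step 2**
Reactants: 2, 6-bromo-7-methyl-1,4-dioxaspiro[4.4]non-6-ene
Product: 3, 6-ethenyl-7-methyl-1,4-dioxaspiro[4.4]non-6-ene
Conditions: vinyl-Bpin, Pd(dppf)Cl2 (5 mol %), K3PO4, dioxane/H2O, 80 °C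
Reagents that add atoms: vinylboronic acid pinacol ester, C=CB1OC(C)(C)C(C)(C)O1
Why: Suzuki–Miyaura coupling of the alkenyl bromide gives the 1-vinyl-2-methylcyclopentene diene, and the basic medium leaves the ketal intact.

**Step 3**
Reactants: 4, methyl but-3-enoate
Product: 5, methyl 2-diazobut-3-enoate
Conditions: p-ABSA, DBU, MeCN, 0 °C; pentane extraction; used cold the same day
Reagents that add atoms: 4-acetamidobenzenesulfonyl azide, CC(=O)Nc1ccc(cc1)S(=O)(=O)N=[N+]=[N-]
Why: Regitz-type diazo transfer to the DBU-generated dienolate occurs at the α-carbon; the product slowly electrocyclises to a pyrazole, so it is not stored.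

**Step 4 (key step)**
Reactants: 3, 6-ethenyl-7-methyl-1,4-dioxaspiro[4.4]non-6-ene; 5, methyl 2-diazobut-3-enoate
Product: 6, methyl (8aR)-3,3-(ethylenedioxy)-8a-methyl-1,2,3,5,8,8a-hexahydroazulene-6-carboxylate (alkenes at C3a=C4 and C6=C7)
Conditions: Rh2(S-DOSP)4 (1 mol %), hexanes, −20 °C → rt, slow addition of 5 (2 equiv); then toluene, 80 °C
Reagents that add atoms: none (N2 is lost from 5)
Why: The donor/acceptor Rh carbenoid cyclopropanates only the monosubstituted vinyl group of 3, giving the cis-divinylcyclopropane (vinyl cis to cyclopentenyl, ester trans) with catalyst-controlled absolute configuration; the boat-TS divinylcyclopropane–cycloheptadiene (Cope) rearrangement then transfers that chirality stereospecifically to C8a while forming the C8–C8a bond, the ring and both alkenes in their final positions (tandem cyclopropanation/Cope, formal [4+3]).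

**Step 5**
Reactants: 6, the cycloheptadiene ester from step 4
Product: 7, methyl (3aS,4S,8aR)-3,3-(ethylenedioxy)-4-hydroxy-8a-methyl-1,2,3,3a,4,5,8,8a-octahydroazulene-6-carboxylate (trans-fused; H3a and O4 both anti to the 8a-Me)
Conditions: BH3·SMe2 (1.2 equiv), THF, 0 °C → rt; then NaBO3·4H2O, THF/H2O
Reagents that add atoms: sodium perborate (oxygen source), B(=O)O[O-].[Na+]
Why: In this hydroboration–oxidation the borane takes only the electron-rich C3a=C4 alkene (C6=C7 is ester-deactivated), puts boron on the less substituted C4, and adds syn from the face opposite the pseudo-axial C8a methyl (the Δ5-steroid logic), so C3a–H (trans fusion) and C4–OH are set together and irreversibly, with retention in the C–B oxidation.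

**Step 6**
Reactants: 7, the hydroxy ester from step 5
Product: 8, the 4-O-triethylsilyl ether of 7
Conditions: TESCl, imidazole, DMF, 0 °C → rt
Reagents that add atoms: chlorotriethylsilane, CC[Si](Cl)(CC)CC
Why: Silylation of the only free OH ensures the next two hydride steps act only on the ester carbon; no stereocentre is touched.

**Step 7**
Reactants: 8, the TES-protected ester
Product: 9, the (3aS,4S,8aR)-6-(hydroxymethyl) analogue of 8 (primary allylic alcohol)
Conditions: DIBAL-H (2.5 equiv), CH2Cl2, −78 → 0 °C
Reagents that add atoms: none
Why: DIBAL-H performs a 1,2-reduction of the conjugated ester to the allylic alcohol; the ketal, TES ether and alkene are inert.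

**Step 8**
Reactants: 9, the allylic alcohol
Product: 10, (3aS,4S,8aR)-3,3-(ethylenedioxy)-6,8a-dimethyl-4-(triethylsilyloxy)-1,2,3,3a,4,5,8,8a-octahydroazulene
Conditions: SO3·pyridine, THF, 0 °C; then LiAlH4, 0 °C → rt
Reagents that add atoms: none retained
Why: In this allylic deoxygenation via the sulfate monoester, hydride displaces the primary allylic sulfate by SN2 without transposition, converting the former acceptor group into the C6 methyl and keeping C6=C7 in place.

**Step 9**
Reactants: 10, the ketal/TES ether from step 8
Product: 11, (3aS,4S,8aR)-4-hydroxy-6,8a-dimethyl-2,3a,4,5,8,8a-hexahydroazulen-3(1H)-one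
Conditions: 1 M aq HCl/THF (1:4), 0 °C → rt, short reaction time
Reagents that add atoms: water, O
Why: Acid hydrolysis removes the dioxolane and the TES ether together, and the mild, brief conditions avoid enolisation at C3a (epimerisation) and β-elimination of the C4–OH.

**Step 10**
Reactants: 11, the β-hydroxy ketone
Product: 12, jaeschkeanadiol, (3R,3aS,4S,8aR)-6,8a-dimethyl-3-(propan-2-yl)-1,2,3,3a,4,5,8,8a-octahydroazulene-3,4-diol
Conditions: LaCl3·2LiCl (1.5 equiv), i-PrMgCl (3.5 equiv), THF, −20 → 0 °C
Reagents that add atoms: isopropylmagnesium chloride, CC(C)[Mg]Cl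
Why: In this lanthanide-promoted Grignard 1,2-addition (enolisation and β-hydride reduction suppressed), the first equivalent makes the C4 alkoxide, which chelates the ketone and cannot leave, and isopropyl attacks the face opposite the axial C8a methyl (cis to H3a), giving the 3R carbinol with OH cis to the methyl.

**Step 11**
Reactants: 12, jaeschkeanadiol; 13, 4-methoxybenzoyl chloride
Product: 14, Fertidin
Conditions: 13 (1.3 equiv), DMAP, Et3N, CH2Cl2, rt
Reagents that add atoms: none beyond 13
Why: DMAP-catalysed acylation is selective for the secondary C4–OH because the tertiary C3–OH next to the isopropyl group is unreactive; no stereocentre is touched.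

**Compound list**
1 | 2-bromo-3-methylcyclopent-2-en-1-one | CC1=C(Br)C(=O)CC1 | starting material
2 | 6-bromo-7-methyl-1,4-dioxaspiro[4.4]non-6-ene | CC1=C(Br)C2(CC1)OCCO2 | intermediate
3 | 6-ethenyl-7-methyl-1,4-dioxaspiro[4.4]non-6-ene | C=CC1=C(C)CCC12OCCO2 | intermediate
4 | methyl but-3-enoate | C=CCC(=O)OC | starting material
5 | methyl 2-diazobut-3-enoate | C=CC(=[N+]=[N-])C(=O)OC | intermediate
6 | (8aR)-hexahydroazulene-6-carboxylate 3-ketal | COC(=O)C1=CC[C@@]2(C)CCC3(OCCO3)C2=CC1 | intermediate
7 | (3aS,4S,8aR)-4-hydroxy ester ketal | O[C@H]1CC(C(=O)OC)=CC[C@@]2(C)CCC3(OCCO3)[C@H]12 | intermediate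
8 | 4-O-TES ether of 7 | CC[Si](CC)(CC)O[C@H]1CC(C(=O)OC)=CC[C@@]2(C)CCC3(OCCO3)[C@H]12 | intermediate
9 | 6-hydroxymethyl compound | CC[Si](CC)(CC)O[C@H]1CC(CO)=CC[C@@]2(C)CCC3(OCCO3)[C@H]12 | intermediate
10 | 6-methyl ketal TES ether | CC[Si](CC)(CC)O[C@H]1CC(C)=CC[C@@]2(C)CCC3(OCCO3)[C@H]12 | intermediate
11 | (3aS,4S,8aR)-4-hydroxy-6,8a-dimethylhexahydroazulen-3-one | O[C@H]1CC(C)=CC[C@@]2(C)CCC(=O)[C@H]12 | intermediate
12 | jaeschkeanadiol | O[C@H]1CC(C)=CC[C@@]2(C)CC[C@@](O)(C(C)C)[C@H]12 | intermediate
13 | 4-methoxybenzoyl chloride | COc1ccc(cc1)C(Cl)=O | starting material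
14 | Fertidin | COc1ccc(C(=O)O[C@H]2CC(C)=CC[C@@]3(C)CC[C@@](O)(C(C)C)[C@H]23)cc1 | target

**Totals**
Total steps: 11.
Longest linear sequence: 10 (1→2→3→6→7→8→9→10→11→12→14).

**Three steps most likely to fail**
1. **Step 4.**
   - Risk: the twisted, hindered diene may cyclopropanate slowly or with reduced ee. The Cope must also build a quaternary centre with an inward-pointing methyl.
   - Fallback: decouple the two events. Cyclopropanate unhindered vinyl-Bpin with 5 under the same catalyst to get the enantioenriched cis-2-boryl-1-vinylcyclopropanecarboxylate. Join it to bromide 2 by a stereoretentive Suzuki coupling. This gives the same divinylcyclopropane, which is then rearranged thermally.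
2. **Step 5.**
   - Risk: the face selectivity, or the selectivity for C3a=C4 over the enoate, may be inadequate.
   - Fallback: run steps 7–8 on 6 first (ester → CH3) and hydrolyse the ketal to the C3-enone. Only C3a=C4 is then electrophilic. Install O4 by Cu-catalysed conjugate borylation (B2pin2) and oxidation, anti to the methyl. C3a is then set by protonation of the enolate.
3. **Step 10**, together with the sensitive ketol 11 from step 9.
   - Risk: enolisation, retro-aldol cleavage or poor facial selectivity.
   - Fallback: use a TBS ether at O4 and remove the ketal under neutral conditions (I2/acetone). Add the smaller, non-reducing 2-propenylcerium reagent to the silyloxy ketone. Saturate the 1,1-disubstituted alkene selectively (diimide or Wilkinson hydrogenation), then desilylate and acylate.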